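**Plan**

- Numbering (germacranolide): ring carbons C1–C10 with the Z alkene C1=C10 (methyl C14 on C10) and the E alkene C4=C5 (methyl C15 on C4); C6 bears the secondary angelate, C7 is the ring-fusion carbon, C8 bears the lactone oxygen, C11 (methyl C13) bears the tertiary angelate, C12 is the lactone carbonyl.
- Enabling feature: C8 of the ten-membered ring is homoallylic to the Z-trisubstituted C1=C10 alkene and γ to C12. The ring bond C8–C9, the 8R centre, the Z geometry and then the five-membered lactone can therefore all come from one C8 aldehyde that carries a C1-borylated 2-methylallyl unit and a C12 ester.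
- Cuts, in order: the two angelate C–O bonds (O6, O11); the lactone bond O8–C12 together with the ring bond C8–C9; the C1–B bond (back to a C9 allylic carbonate); the C6–C7 bond (aldol). This leaves an enal from geranyl acetate (C1–C6, C9, C10, C14, C15) and an imide from citramalic acid (C7, C8, C11–C13).
- Forward: the chain is joined at C6–C7, boron is placed on C1, C8 is reduced to the aldehyde, then the ten-membered carbocycle closes first and the γ-lactone second in one operation; desilylation and double angeloylation finish.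
- Stereochemistry: C11 from (R)-citramalic acid; C6 and C7 from an auxiliary-controlled syn-aldol; C1 from a chiral copper catalyst; C8 and the Z geometry of C1=C10 from C1 through the chair of the allylboration; E C4=C5 from geranyl acetate; angelate geometry from angelic acid.

Key step: step 13

Remark on the chemistry: the antipode of QuinoxP* used is the one that furnishes the 1R boronate from the E-configured 2-methylallyl carbonate 17; the sense is checked on a model carbonate.

**Route**

Step 1
Reactants: 1 geranyl acetate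
Product: 2 (2E,6E)-8-hydroxy-3,7-dimethylocta-2,6-dien-1-yl acetate
Conditions: SeO2 (0.1 equiv), tBuOOH, salicylic acid (0.1 equiv), CH2Cl2, rt
Reagents that add atoms: tert-butyl hydroperoxide, CC(C)(C)OO
Why: Riley allylic oxidation run catalytically in SeO2 (ene reaction, then [2,3]-sigmatropic shift) should attack the electron-richer distal alkene and oxidise only its E-methyl group, giving the primary allylic alcohol that becomes C9.

Step 2
Reactants: 2 (2E,6E)-8-hydroxy-3,7-dimethylocta-2,6-dien-1-yl acetate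
Product: 3 (2E,6E)-8-[(tert-butoxycarbonyl)oxy]-3,7-dimethylocta-2,6-dien-1-yl acetate
Conditions: Boc2O, DMAP (cat.), CH2Cl2, 0 °C to rt
Reagents that add atoms: di-tert-butyl dicarbonate, CC(C)(C)OC(=O)OC(=O)OC(C)(C)C
Why: DMAP-catalysed O-acylation of the primary allylic alcohol installs a tert-butyl carbonate, the leaving group for the later allylic substitution, in a form hindered enough to outlast the acetate.

Step 3
Reactants: 3 (2E,6E)-8-[(tert-butoxycarbonyl)oxy]-3,7-dimethylocta-2,6-dien-1-yl acetate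
Product: 4 tert-butyl (2E,6E)-8-hydroxy-2,6-dimethylocta-2,6-dien-1-yl carbonate
Conditions: K2CO3 (0.2 equiv), MeOH, 0 °C
Reagents that add atoms: none
Why: base-catalysed transesterification with methanol should remove the unhindered acetate well before methoxide attacks the carbonate carbonyl, which is shielded by the tert-butyl group.

Step 4
Reactants: 4 tert-butyl (2E,6E)-8-hydroxy-2,6-dimethylocta-2,6-dien-1-yl carbonate
Product: 5 tert-butyl (2E,6E)-2,6-dimethyl-8-oxoocta-2,6-dien-1-yl carbonate
Conditions: MnO2, CH2Cl2, rt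
Reagents that add atoms: none
Why: MnO2 oxidation of an allylic alcohol stops at the enal and should not isomerise the E alkene that becomes C4=C5.

Step 5
Reactants: 6 (R)-citramalic acid
Product: 7 2-[(4R)-2,2,4-trimethyl-5-oxo-1,3-dioxolan-4-yl]acetic acid
Conditions: 2,2-dimethoxypropane, TsOH·H2O (cat.), rt
Reagents that add atoms: 2,2-dimethoxypropane, COC(C)(C)OC
Why: acid-catalysed transacetalisation should engage the α-hydroxy acid as the five-membered dioxolanone in preference to the six-membered alternative, which sets the two carboxyl groups apart (C12 masked, C8 free) without touching C11.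

Step 6
Reactants: 7 2-[(4R)-2,2,4-trimethyl-5-oxo-1,3-dioxolan-4-yl]acetic acid
Product: 8 (3R)-3-hydroxy-4-methoxy-3-methyl-4-oxobutanoic acid
Conditions: NaOMe (2.2 equiv), MeOH, 0 °C to rt; then aq. HCl
Reagents that add atoms: sodium methoxide, C[O-].[Na+]
Why: nucleophilic acyl substitution by methoxide at the activated dioxolanone carbonyl gives the C12 methyl ester with loss of acetone, while the C8 carboxylate is inert and the quaternary C11 centre cannot epimerise.

Step 7
Reactants: 8 (3R)-3-hydroxy-4-methoxy-3-methyl-4-oxobutanoic acid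
Product: 10 (3R)-4-methoxy-3-methyl-4-oxo-3-(triethylsilyloxy)butanoic acid, via bis(triethylsilyl) derivative 9 (not isolated)
Conditions: TESOTf (2.3 equiv), 2,6-lutidine, CH2Cl2, 0 °C; then MeOH/H2O, rt
Reagents that add atoms: triethylsilyl triflate, CC[Si](CC)(CC)OS(=O)(=O)C(F)(F)F
Why: silylation with a silyl triflate protects the tertiary C11 hydroxyl, and the silyl ester formed alongside is hydrolysed selectively because silyl esters are far more labile than tertiary silyl ethers.

Step 8
Reactants: 10 (3R)-4-methoxy-3-methyl-4-oxo-3-(triethylsilyloxy)butanoic acid; 11 (4R)-4-benzyl-5,5-dimethyl-1,3-oxazolidin-2-one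
Product: 13 methyl (2R)-4-[(4R)-4-benzyl-5,5-dimethyl-2-oxo-1,3-oxazolidin-3-yl]-2-methyl-4-oxo-2-(triethylsilyloxy)butanoate, via mixed pivalic anhydride 12 (not isolated)
Conditions: PivCl, Et3N, THF, −20 °C; then LiCl, 11, rt
Reagents that add atoms: none
Why: N-acylation of the oxazolidinone through a mixed pivalic anhydride under LiCl/Et3N activation, attack occurring at the less hindered of the two anhydride carbonyls.

Step 9
Reactants: 13 methyl (2R)-4-[(4R)-4-benzyl-5,5-dimethyl-2-oxo-1,3-oxazolidin-3-yl]-2-methyl-4-oxo-2-(triethylsilyloxy)butanoate; 5 tert-butyl (2E,6E)-2,6-dimethyl-8-oxoocta-2,6-dien-1-yl carbonate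
Product: 16 methyl (2R,3S,4S,5E,9E)-3-{[(4R)-4-benzyl-5,5-dimethyl-2-oxo-1,3-oxazolidin-3-yl]carbonyl}-11-[(tert-butoxycarbonyl)oxy]-4-hydroxy-2,6,10-trimethyl-2-(triethylsilyloxy)undeca-5,9-dienoate, via Z-boron enolate 14 (not isolated), via boron aldolate 15 (not isolated)
Conditions: Bu2BOTf, iPr2NEt, CH2Cl2, 0 °C; 5, −78 to 0 °C; then pH 7 buffer, MeOH, H2O2, 0 °C
Reagents that add atoms: none
Why: Evans syn-aldol reaction, in which the Z-configured boron enolate reacts through a Zimmerman–Traxler chair on the face remote from the benzyl group of the (4R)-auxiliary, should set 6S and 7S (C6–O syn to C7–C11) irrespective of the remote C11 centre.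

Step 10
Reactants: 16 aldol adduct (name as in step 9)
Product: 17 methyl (2R,3S,4S,5E,9E)-3-{[(4R)-4-benzyl-5,5-dimethyl-2-oxo-1,3-oxazolidin-3-yl]carbonyl}-11-[(tert-butoxycarbonyl)oxy]-4-(tert-butyldimethylsilyloxy)-2,6,10-trimethyl-2-(triethylsilyloxy)undeca-5,9-dienoate
Conditions: TBSOTf, 2,6-lutidine, CH2Cl2, −78 °C (crude 16 used at once)
Reagents that add atoms: tert-butyldimethylsilyl triflate, CC(C)(C)[Si](C)(C)OS(=O)(=O)C(F)(F)F
Why: silyl triflate silylation at low temperature caps the C6 hydroxyl before it can lactonise onto the C12 ester, and at −78 °C should leave the tert-butyl carbonate and the tertiary silyl ether untouched.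

Step 11
Reactants: 17 silyl ether (name as in step 10); 18 bis(pinacolato)diboron
Product: 19 methyl (2R,3S,4S,5E,9R)-3-{[(4R)-4-benzyl-5,5-dimethyl-2-oxo-1,3-oxazolidin-3-yl]carbonyl}-4-(tert-butyldimethylsilyloxy)-2,6,10-trimethyl-9-(4,4,5,5-tetramethyl-1,3,2-dioxaborolan-2-yl)-2-(triethylsilyloxy)undeca-5,10-dienoate
Conditions: CuCl (10 mol%), QuinoxP* (12 mol%, the appropriate antipode), KOtBu (12 mol%), THF, 0 °C to rt
Reagents that add atoms: none
Why: copper-catalysed enantioselective γ-selective (SN2′) boryl substitution of an allylic carbonate, in which borylcupration of C1=C10 places boron on C1 and β-elimination of the carbonate forms C10=C9, so that the chiral bisphosphine–copper catalyst, not the remote stereocentres, should fix 1R.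

Step 12
Reactants: 19 allylboronate (name as in step 11)
Product: 21 methyl (2R,3S,4S,5E,9R)-4-(tert-butyldimethylsilyloxy)-3-formyl-2,6,10-trimethyl-9-(4,4,5,5-tetramethyl-1,3,2-dioxaborolan-2-yl)-2-(triethylsilyloxy)undeca-5,10-dienoate, via aluminium hemiaminal 20 (not isolated)
Conditions: iBu2AlH (1.2 equiv), CH2Cl2, −78 °C; then aq. potassium sodium tartrate; crude aldehyde used directly
Reagents that add atoms: none
Why: hydride reduction of an N-acyl 5,5-dimethyloxazolidinone stops at the aluminium-chelated hemiaminal (the gem-dimethyl group blocks ring opening), which releases the aldehyde on work-up without epimerising C7, while the neopentylic C12 ester next to the silyloxy group should react more slowly.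

Step 13
Reactants: 21 aldehyde (name as in step 12)
Product: 23 (3R,3aS,4S,5E,9Z,11aR)-4-(tert-butyldimethylsilyloxy)-3,6,10-trimethyl-3-(triethylsilyloxy)-3a,4,7,8,11,11a-hexahydrocyclodeca[b]furan-2(3H)-one, via O8-boryl hydroxy ester 22 (not isolated)
Conditions: toluene (2 mM), 60 °C; then PPTS (0.2 equiv), 60 °C
Reagents that add atoms: none
Why: Proposed new method: the C1 pinacol boronate binds the C8 aldehyde oxygen and C9 adds to C8 through a closed six-membered chair (allyl transfer with allylic transposition), which forms C8–C9, moves the alkene to C1=C10 and leaves an O8 borate that then attacks the C12 methyl ester and passes methoxide to boron. The closest known reactions are the intermolecular additions of α-substituted 2-methylallyl pinacol boronates to aldehydes, which give Z homoallylic alcohols with transfer of chirality, the intramolecular allylborations that close five- to eight-membered rings, and the allylboration–lactonisation of ester-bearing aldehydes. The carbocycle closes by a 10-exo-trig addition to the aldehyde, the four-atom C3–C6 tether with its E alkene bridging the axial C2 and equatorial C7 positions of the chair; the lactone closes by a 5-exo-trig acyl substitution at C12, completed by PPTS if the hydroxy ester persists. The one new stereocentre, C8, is controlled by the C1 boronate centre: with C2 axial (away from the pinacol methyl groups and free of A(1,2) strain with the C10 methyl) and C7 equatorial, the 1R boronate delivers C9 to the aldehyde face that gives 8R, and the same chair fixes the Z geometry of C1=C10. The step needs ring closure to outrun intermolecular allylboration and the chair preference to override the Felkin bias of C7; high dilution, the low background reactivity of pinacol allylboronates (which lets the aldehyde be unmasked last) and the 2-methyl group that disfavours an equatorial C2 are relied on for this.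

Step 14
Reactants: 23 bis-silyl lactone (name as in step 13)
Product: 24 (3R,3aR,4S,5E,9Z,11aR)-3,4-dihydroxy-3,6,10-trimethyl-3a,4,7,8,11,11a-hexahydrocyclodeca[b]furan-2(3H)-one
Conditions: HF·pyridine, pyridine, THF, 0 °C to rt
Reagents that add atoms: none
Why: fluoride-induced desilylation under buffered, weakly acidic conditions removes both silyl ethers without generating the alkoxides that could shift the lactone from O8 to O6.

Step 15
Reactants: 24 diol (name as in step 14); 25 angelic acid
Product: 27 (3R,3aS,4S,5E,9Z,11aR)-3,6,10-trimethyl-2-oxo-2,3,3a,4,7,8,11,11a-octahydrocyclodeca[b]furan-3,4-diyl bis[(Z)-2-methylbut-2-enoate], via angelic trichlorobenzoic anhydride 26 (not isolated)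
Conditions: 25 (6 equiv), 2,4,6-trichlorobenzoyl chloride, Et3N, toluene, rt; then 24, 80 °C
Reagents that add atoms: none
Why: Yamaguchi-type esterification through the 2,4,6-trichlorobenzoyl mixed anhydride without a nucleophilic catalyst, conditions that acylate hindered alcohols with angelic acid without Z-to-E isomerisation, should esterify both the secondary O6 and the tertiary O11 hydroxyl.

**Compound list**

1 | geranyl acetate | CC(C)=CCC/C(C)=C/COC(C)=O | starting material
2 | (2E,6E)-8-hydroxy-3,7-dimethylocta-2,6-dien-1-yl acetate | CC(=O)OC/C=C(\C)CC/C=C(\C)CO | intermediate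
3 | (2E,6E)-8-[(tert-butoxycarbonyl)oxy]-3,7-dimethylocta-2,6-dien-1-yl acetate | CC(=O)OC/C=C(\C)CC/C=C(\C)COC(=O)OC(C)(C)C | intermediate
4 | tert-butyl (2E,6E)-8-hydroxy-2,6-dimethylocta-2,6-dien-1-yl carbonate | OC/C=C(\C)CC/C=C(\C)COC(=O)OC(C)(C)C | intermediate
5 | tert-butyl (2E,6E)-2,6-dimethyl-8-oxoocta-2,6-dien-1-yl carbonate | O=C/C=C(\C)CC/C=C(\C)COC(=O)OC(C)(C)C | intermediate
6 | (R)-citramalic acid | OC(=O)[C@](C)(O)CC(=O)O | starting material
7 | 2-[(4R)-2,2,4-trimethyl-5-oxo-1,3-dioxolan-4-yl]acetic acid | CC1(C)OC(=O)[C@@](C)(CC(=O)O)O1 | intermediate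
8 | (3R)-3-hydroxy-4-methoxy-3-methyl-4-oxobutanoic acid | COC(=O)[C@](C)(O)CC(=O)O | intermediate
9 | triethylsilyl (3R)-4-methoxy-3-methyl-4-oxo-3-(triethylsilyloxy)butanoate | COC(=O)[C@](C)(O[Si](CC)(CC)CC)CC(=O)O[Si](CC)(CC)CC | intermediate (not isolated)
10 | (3R)-4-methoxy-3-methyl-4-oxo-3-(triethylsilyloxy)butanoic acid | COC(=O)[C@](C)(O[Si](CC)(CC)CC)CC(=O)O | intermediate
11 | (4R)-4-benzyl-5,5-dimethyl-1,3-oxazolidin-2-one (commercial auxiliary) | O=C1N[C@H](Cc2ccccc2)C(C)(C)O1 | starting material
12 | mixed anhydride of 10 with pivalic acid | COC(=O)[C@](C)(O[Si](CC)(CC)CC)CC(=O)OC(=O)C(C)(C)C | intermediate (not isolated)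
13 | methyl (2R)-4-[(4R)-4-benzyl-5,5-dimethyl-2-oxo-1,3-oxazolidin-3-yl]-2-methyl-4-oxo-2-(triethylsilyloxy)butanoate | COC(=O)[C@](C)(O[Si](CC)(CC)CC)CC(=O)N1C(=O)OC(C)(C)[C@H]1Cc1ccccc1 | intermediate
14 | Z-configured dibutylboron enolate of 13 | CCCCB(CCCC)O/C(=C\[C@@](C)(O[Si](CC)(CC)CC)C(=O)OC)N1C(=O)OC(C)(C)[C@H]1Cc1ccccc1 | intermediate (not isolated)
15 | O6-dibutylboryl aldolate of 16 | O=C(N1C(=O)OC(C)(C)[C@H]1Cc1ccccc1)[C@H]([C@@](C)(O[Si](CC)(CC)CC)C(=O)OC)[C@@H](OB(CCCC)CCCC)/C=C(\C)CC/C=C(\C)COC(=O)OC(C)(C)C | intermediate (not isolated)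
16 | methyl (2R,3S,4S,5E,9E)-3-{[(4R)-4-benzyl-5,5-dimethyl-2-oxo-1,3-oxazolidin-3-yl]carbonyl}-11-[(tert-butoxycarbonyl)oxy]-4-hydroxy-2,6,10-trimethyl-2-(triethylsilyloxy)undeca-5,9-dienoate (6S,7S,11R in ring numbering) | O=C(N1C(=O)OC(C)(C)[C@H]1Cc1ccccc1)[C@H]([C@@](C)(O[Si](CC)(CC)CC)C(=O)OC)[C@@H](O)/C=C(\C)CC/C=C(\C)COC(=O)OC(C)(C)C | intermediate
17 | 4-O-tert-butyldimethylsilyl ether of 16 | O=C(N1C(=O)OC(C)(C)[C@H]1Cc1ccccc1)[C@H]([C@@](C)(O[Si](CC)(CC)CC)C(=O)OC)[C@@H](O[Si](C)(C)C(C)(C)C)/C=C(\C)CC/C=C(\C)COC(=O)OC(C)(C)C | intermediate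
18 | bis(pinacolato)diboron | CC1(C)OB(OC1(C)C)B1OC(C)(C)C(C)(C)O1 | starting material
19 | methyl (2R,3S,4S,5E,9R)-3-{[(4R)-4-benzyl-5,5-dimethyl-2-oxo-1,3-oxazolidin-3-yl]carbonyl}-4-(tert-butyldimethylsilyloxy)-2,6,10-trimethyl-9-(4,4,5,5-tetramethyl-1,3,2-dioxaborolan-2-yl)-2-(triethylsilyloxy)undeca-5,10-dienoate (1R boronate) | O=C(N1C(=O)OC(C)(C)[C@H]1Cc1ccccc1)[C@H]([C@@](C)(O[Si](CC)(CC)CC)C(=O)OC)[C@@H](O[Si](C)(C)C(C)(C)C)/C=C(\C)CC[C@@H](B1OC(C)(C)C(C)(C)O1)C(C)=C | intermediate
20 | diisobutylaluminium alkoxide of the C8 N,O-hemiaminal of 19 (C8 configuration undefined) | CC(C)C[Al](CC(C)C)OC(N1C(=O)OC(C)(C)[C@H]1Cc1ccccc1)[C@H]([C@@](C)(O[Si](CC)(CC)CC)C(=O)OC)[C@@H](O[Si](C)(C)C(C)(C)C)/C=C(\C)CC[C@@H](B1OC(C)(C)C(C)(C)O1)C(C)=C | intermediate (not isolated)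
21 | methyl (2R,3S,4S,5E,9R)-4-(tert-butyldimethylsilyloxy)-3-formyl-2,6,10-trimethyl-9-(4,4,5,5-tetramethyl-1,3,2-dioxaborolan-2-yl)-2-(triethylsilyloxy)undeca-5,10-dienoate (C8 aldehyde, key-step precursor) | O=C[C@H]([C@@](C)(O[Si](CC)(CC)CC)C(=O)OC)[C@@H](O[Si](C)(C)C(C)(C)C)/C=C(\C)CC[C@@H](B1OC(C)(C)C(C)(C)O1)C(C)=C | intermediate
22 | methyl (2R)-2-[(1S,2S,3E,7Z,10R)-2-(tert-butyldimethylsilyloxy)-4,8-dimethyl-10-[(4,4,5,5-tetramethyl-1,3,2-dioxaborolan-2-yl)oxy]cyclodeca-3,7-dien-1-yl]-2-(triethylsilyloxy)propanoate | CC(C)(C)[Si](C)(C)O[C@H]1/C=C(\C)CC/C=C(/C)C[C@@H](OB2OC(C)(C)C(C)(C)O2)[C@@H]1[C@@](C)(O[Si](CC)(CC)CC)C(=O)OC | intermediate (not isolated)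
23 | (3R,3aS,4S,5E,9Z,11aR)-4-(tert-butyldimethylsilyloxy)-3,6,10-trimethyl-3-(triethylsilyloxy)-3a,4,7,8,11,11a-hexahydrocyclodeca[b]furan-2(3H)-one | CC(C)(C)[Si](C)(C)O[C@H]1/C=C(\C)CC/C=C(/C)C[C@H]2OC(=O)[C@](C)(O[Si](CC)(CC)CC)[C@H]12 | intermediate
24 | (3R,3aR,4S,5E,9Z,11aR)-3,4-dihydroxy-3,6,10-trimethyl-3a,4,7,8,11,11a-hexahydrocyclodeca[b]furan-2(3H)-one | O[C@H]1/C=C(\C)CC/C=C(/C)C[C@H]2OC(=O)[C@](C)(O)[C@H]12 | intermediate
25 | angelic acid | C/C=C(/C)C(=O)O | starting material
26 | (Z)-2-methylbut-2-enoic 2,4,6-trichlorobenzoic anhydride | C/C=C(/C)C(=O)OC(=O)c1c(Cl)cc(Cl)cc1Cl | intermediate (not isolated)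
27 | CNP0391997.3, (3R,3aS,4S,5E,9Z,11aR)-3,6,10-trimethyl-2-oxo-2,3,3a,4,7,8,11,11a-octahydrocyclodeca[b]furan-3,4-diyl bis[(Z)-2-methylbut-2-enoate] | C/C=C(/C)C(=O)O[C@H]1/C=C(\C)CC/C=C(/C)C[C@H]2OC(=O)[C@](C)(OC(=O)/C(C)=C\C)[C@H]12 | target

**Step count**

Total: 15 steps. Longest linear sequence: 11 steps (steps 1–4, then 9–15; the citramalate branch, steps 5–8 then 9–15, is equally long).

**Steps most likely to fail**

1. Step 13 (macrocyclising allylboration). Ring closure may lose to intermolecular allylboration if the E-configured C3–C6 tether cannot reach across the chair. Closure may also go through the alternative chair with C2 equatorial, or through a boat, and give the E alkene or the 8S epimer. A silyloxy group may be lost from the aldehyde by β-elimination on prolonged heating.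
   The fallback uses known reactions, needs no chiral allylboronate, sets out from imide 13 and returns at 23. Hex-1-en-5-yne (commercial) is methylaluminated (Negishi carboalumination: AlMe3, Cp2ZrCl2 cat.) and the alkenylalane trapped with paraformaldehyde to give (E)-3-methylhepta-2,6-dien-1-ol F1, which MnO2 oxidises to (E)-3-methylhepta-2,6-dienal F2. The Evans syn-aldol reaction of 13 with F2 under the conditions of step 9 should give the vinyl-terminated aldol adduct F3, which is silylated as in step 10 to the TBS ether F4 and reduced as in step 12 to the C8 aldehyde F5. Brown methallylation with the antipode of B-methallyldiisopinocampheylborane that adds to the Re face of the aldehyde (Et2O, −78 °C; NaBO3·4H2O work-up) sets 8R by reagent control and gives the homoallylic hydroxy ester F6. PPTS in toluene closes the lactone to give the methallyl lactone F7. Ring-closing metathesis of the vinyl and methallyl groups (second-generation Grubbs catalyst, (H2IMes)(PCy3)Cl2Ru=CHPh, toluene, 1 mM, 80 °C) then forms C1=C10 with loss of ethene, the ten-membered ring holding the new trisubstituted alkene in the ring-cis (Z) geometry, and gives 23.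

2. Step 11 (copper-catalysed allylic borylation). Borylcupration of the trisubstituted C1=C10 alkene may be slow because copper must bind the fully substituted C10. Direct α-substitution may give the linear boronate, or facial selectivity may be poor and give C1 epimers that the remote stereocentres cannot correct.
   The fallback sets the C1–B centre by reagent control before the fragments are joined (sparteine-mediated lithiation–borylation); it sets out from imide 13 with a new aldehyde partner and returns at 19. Pent-4-yn-1-ol (commercial) is carbamoylated (iPr2NCOCl, Et3N) to pent-4-yn-1-yl N,N-diisopropylcarbamate F8. Negishi carboalumination (AlMe3, Cp2ZrCl2 cat.) and trapping with paraformaldehyde give (E)-6-hydroxy-4-methylhex-4-en-1-yl N,N-diisopropylcarbamate F9, protected (TBSCl, imidazole) as the silyl ether F10. Deprotonation with sBuLi/(−)-sparteine (Et2O, −78 °C), addition of isopropenylboronic acid pinacol ester and warming (1,2-metallate shift with loss of the carbamate) should give the (R)-configured allylboronate F11. Mild methanolysis (PPTS, MeOH) frees the allylic alcohol F12, and MnO2 gives the boryl enal F13, which is used at once because such a hindered pinacol allylboronate adds to aldehydes only slowly at or below 0 °C. The Evans syn-aldol reaction of 13 with F13 at −78 °C, with a non-oxidative work-up to spare the C–B bond, gives the boryl aldol adduct F14, and silylation as in step 10 gives 19.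

3. Step 15 (double angeloylation). Acylation of the hindered tertiary C11 hydroxyl may stay incomplete. Forcing or nucleophile-catalysed conditions may isomerise the angelate to the E (tiglate) ester, and base may shift the lactone to O6 before O6 is acylated.
   The fallback separates acylation from the creation of the Z alkene; it sets out from diol 24 and returns at 27. Both hydroxyls are acylated with 2-[bis(2,2,2-trifluoroethoxy)phosphoryl]propanoyl chloride (Et3N, DMAP, CH2Cl2, heated if needed, since no alkene geometry is at stake) to give the bis(phosphonopropionate) F15. A double Still–Gennari olefination (KN(SiMe3)2, 18-crown-6, acetaldehyde, THF, −78 °C) then forms both (Z)-2-methylbut-2-enoates; the lactone has no enolisable hydrogen at C11.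

**Further compounds**

F1 | step 13 | (E)-3-methylhepta-2,6-dien-1-ol | OC/C=C(\C)CCC=C
F2 | step 13 | (E)-3-methylhepta-2,6-dienal | O=C/C=C(\C)CCC=C
F3 | step 13 | vinyl-terminated aldol adduct, methyl (2R,3S,4S,5E)-3-{[(4R)-4-benzyl-5,5-dimethyl-2-oxo-1,3-oxazolidin-3-yl]carbonyl}-4-hydroxy-2,6-dimethyl-2-(triethylsilyloxy)deca-5,9-dienoate | O=C(N1C(=O)OC(C)(C)[C@H]1Cc1ccccc1)[C@H]([C@@](C)(O[Si](CC)(CC)CC)C(=O)OC)[C@@H](O)/C=C(\C)CCC=C
F4 | step 13 | 4-O-tert-butyldimethylsilyl ether of F3 | O=C(N1C(=O)OC(C)(C)[C@H]1Cc1ccccc1)[C@H]([C@@](C)(O[Si](CC)(CC)CC)C(=O)OC)[C@@H](O[Si](C)(C)C(C)(C)C)/C=C(\C)CCC=C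
F5 | step 13 | methyl (2R,3S,4S,5E)-4-(tert-butyldimethylsilyloxy)-3-formyl-2,6-dimethyl-2-(triethylsilyloxy)deca-5,9-dienoate | O=C[C@H]([C@@](C)(O[Si](CC)(CC)CC)C(=O)OC)[C@@H](O[Si](C)(C)C(C)(C)C)/C=C(\C)CCC=C
F6 | step 13 | homoallylic hydroxy ester from methallylation of F5 (8R in ring numbering) | C=C(C)C[C@@H](O)[C@H]([C@@](C)(O[Si](CC)(CC)CC)C(=O)OC)[C@@H](O[Si](C)(C)C(C)(C)C)/C=C(\C)CCC=C
F7 | step 13 | methallyl lactone, (3R,4S,5R)-4-[(1S,2E)-1-(tert-butyldimethylsilyloxy)-3-methylhepta-2,6-dien-1-yl]-3-methyl-5-(2-methylallyl)-3-(triethylsilyloxy)oxolan-2-one | CC(C)(C)[Si](C)(C)O[C@@H](/C=C(\C)CCC=C)[C@@H]1[C@@H](CC(C)=C)OC(=O)[C@]1(C)O[Si](CC)(CC)CC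
F8 | step 11 | pent-4-yn-1-yl N,N-diisopropylcarbamate | C#CCCCOC(=O)N(C(C)C)C(C)C
F9 | step 11 | (E)-6-hydroxy-4-methylhex-4-en-1-yl N,N-diisopropylcarbamate | OC/C=C(\C)CCCOC(=O)N(C(C)C)C(C)C
F10 | step 11 | (E)-6-(tert-butyldimethylsilyloxy)-4-methylhex-4-en-1-yl N,N-diisopropylcarbamate | CC(C)(C)[Si](C)(C)OC/C=C(\C)CCCOC(=O)N(C(C)C)C(C)C
F11 | step 11 | tert-butyldimethylsilyl ether of (2E,6R)-3,7-dimethyl-6-(4,4,5,5-tetramethyl-1,3,2-dioxaborolan-2-yl)octa-2,7-dien-1-ol | CC(C)(C)[Si](C)(C)OC/C=C(\C)CC[C@@H](B1OC(C)(C)C(C)(C)O1)C(C)=C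
F12 | step 11 | (2E,6R)-3,7-dimethyl-6-(4,4,5,5-tetramethyl-1,3,2-dioxaborolan-2-yl)octa-2,7-dien-1-ol | OC/C=C(\C)CC[C@@H](B1OC(C)(C)C(C)(C)O1)C(C)=C
F13 | step 11 | (2E,6R)-3,7-dimethyl-6-(4,4,5,5-tetramethyl-1,3,2-dioxaborolan-2-yl)octa-2,7-dienal | O=C/C=C(\C)CC[C@@H](B1OC(C)(C)C(C)(C)O1)C(C)=C
F14 | step 11 | boryl aldol adduct (19 with a free C6 hydroxyl) | O=C(N1C(=O)OC(C)(C)[C@H]1Cc1ccccc1)[C@H]([C@@](C)(O[Si](CC)(CC)CC)C(=O)OC)[C@@H](O)/C=C(\C)CC[C@@H](B1OC(C)(C)C(C)(C)O1)C(C)=C
F15 | step 15 | O6,O11-bis{2-[bis(2,2,2-trifluoroethoxy)phosphoryl]propanoate} of diol 24 | CC(C(=O)O[C@H]1/C=C(\C)CC/C=C(/C)C[C@H]2OC(=O)[C@](C)(OC(=O)C(C)P(=O)(OCC(F)(F)F)OCC(F)(F)F)[C@H]12)P(=O)(OCC(F)(F)F)OCC(F)(F)F
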